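**Retrosynthetic overview**

1. Locants used below: ring C6 (CH with the acyloxypropyl chain), C7 (alkylidene carbon), C8 and C9 (ring CH2), C10 (carbinol carbon), C11 (quaternary carbon); C16 is the side-chain carbinol. Ester and silyl groups come off first, and the (Z)-enal is traced back to a C7 ring ketone (Horner–Wadsworth–Emmons, then DIBAL).
2. Key disconnection: C7–C8 and C9–C10 are cut together, so the only ring (the cyclohexane) is closed last from an acyclic 1,4-keto aldehyde (C7 aldehyde, C10 methyl ketone) and ethylene used as a 1,2-dianion (zirconocene–ethylene complex).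
3. Enabling feature: in the ring C6–C7–C8–C9–C10–C11 the bare C8H2–C9H2 unit is flanked only by C7 (a latent ketone) and C10 (tertiary carbinol); this 1,4-dioxygenated pattern is the retron of a 1,4-dicarbonyl plus C2, and C6 and C11 carry every other substituent.
4. The keto aldehyde comes from an enantioselective Ireland–Claisen rearrangement of a neryl-type ester (C6–C11 bond, both stereocentres) and Wacker oxidation of the new vinyl group. Nerol thus supplies C10 with its methyl, C11 with its methyl, and C12–C16.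
5. The side chain is built before the rearrangement: allylic oxidation of the neryl terminus, coupling with geranyl phenyl sulfone, desulfonylation and CBS reduction (C16).

Key step: step 14

Remark (assumption): the (S,S)-antipode of the bromoborane controller in step 10 is assumed to give the (2R,3S)-acid; if the sense of induction is the opposite, the (R,R)-antipode is used and nothing else changes.
Abbreviations: TBSO = tert-butyldimethylsilyloxy; TIPSO = triisopropylsilyloxy; Cp = cyclopentadienyl; "side chain" in ring compounds = (3E,5R,7E)-4,8,12-trimethyl-5-(TIPSO)trideca-3,7,11-trien-1-yl.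

**Route**

Step 1
Reactants: 1 5-(TBSO)pentan-1-ol
Product: 2 5-(TBSO)pentanoic acid
Conditions: TEMPO (cat.), PhI(OAc)2 (2.2 equiv), MeCN/H2O 1:1, rt
Reagents that add atoms: water, O
Why: TEMPO/PhI(OAc)2 oxidation of a primary alcohol to the acid through the aldehyde hydrate is mild enough to leave the primary silyl ether in place.

Step 2
Reactants: 2 5-(TBSO)pentanoic acid; 3 nerol
Product: 4 neryl 5-(TBSO)pentanoate
Conditions: DCC, DMAP (cat.), CH2Cl2, 0 °C to rt
Reagents that add atoms: none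
Why: Steglich esterification of a primary allylic alcohol proceeds under neutral conditions without isomerising the (Z)-alkene.

Step 3
Reactants: 4 neryl 5-(TBSO)pentanoate
Product: 6 (2Z,6E)-3,7-dimethyl-8-oxoocta-2,6-dien-1-yl 5-(TBSO)pentanoate, via allylic alcohol 5 (not isolated)
Conditions: SeO2 (0.3 equiv), t-BuOOH, salicylic acid (cat.), CH2Cl2, rt; filter; then MnO2, CH2Cl2, rt
Reagents that add atoms: tert-butyl hydroperoxide, CC(C)(C)OO
Why: SeO2 allylic oxidation (ene reaction then [2,3]-shift) should attack the electron-rich terminal alkene at its (E)-methyl group, the proximal alkene being deactivated by the allylic ester, and MnO2 converges alcohol and aldehyde to the (E)-enal.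

Step 4
Reactants: 7 geranyl bromide
Product: 8 geranyl phenyl sulfone
Conditions: PhSO2Na, DMF, rt
Reagents that add atoms: sodium benzenesulfinate, [Na+].[O-]S(=O)c1ccccc1
Why: SN2 S-alkylation of the sulfinate by the primary allylic bromide should keep the (E)-alkene.

Step 5
Reactants: 8 geranyl phenyl sulfone; 6 (2Z,6E)-3,7-dimethyl-8-oxoocta-2,6-dien-1-yl 5-(TBSO)pentanoate
Product: 10 (2Z,6E,10E)-8-hydroxy-3,7,11,15-tetramethyl-9-(phenylsulfonyl)hexadeca-2,6,10,14-tetraen-1-yl 5-(TBSO)pentanoate (diastereomer mixture at C8/C9), via lithiated sulfone 9 (not isolated)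
Conditions: n-BuLi, THF, −78 °C; then 6, −78 °C; AcOH quench at −78 °C
Reagents that add atoms: none
Why: The α-sulfonyl allylic carbanion should add through its α-carbon in 1,2-fashion to the enal faster than to the alkyl ester at −78 °C; both new stereocentres are erased in steps 6 and 7.

Step 6
Reactants: 10 β-hydroxy sulfone
Product: 11 (2Z,6E,10E)-3,7,11,15-tetramethyl-8-oxo-9-(phenylsulfonyl)hexadeca-2,6,10,14-tetraen-1-yl 5-(TBSO)pentanoate
Conditions: Dess–Martin periodinane, CH2Cl2, 0 °C to rt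
Reagents that add atoms: none
Why: Dess–Martin oxidation of the secondary allylic alcohol gives the β-keto sulfone without touching alkenes, ester or silyl ether.

Step 7
Reactants: 11 β-keto sulfone
Product: 12 (2Z,6E,10E)-3,7,11,15-tetramethyl-8-oxohexadeca-2,6,10,14-tetraen-1-yl 5-(TBSO)pentanoate
Conditions: SmI2 (2.5 equiv), THF/MeOH, −78 °C
Reagents that add atoms: none
Why: SmI2 (divalent samarium) reductive desulfonylation cleaves the C–S bond α to the ketone, and protonation of the samarium enolate at carbon at −78 °C should leave the skipped (E)-alkene where it is.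

Step 8
Reactants: 12 dienone
Product: 13 (2Z,6E,8R,10E)-8-hydroxy-3,7,11,15-tetramethylhexadeca-2,6,10,14-tetraen-1-yl 5-(TBSO)pentanoate
Conditions: (S)-2-methyl-CBS-oxazaborolidine (0.3 equiv), catecholborane, toluene, −78 °C; MeOH, then aq. NaOH work-up
Reagents that add atoms: none
Why: Corey–Bakshi–Shibata reduction with the α-methylalkenyl group as the large substituent should give the (R)-carbinol (C16) from the (S)-catalyst, by analogy with acetophenone giving the (R)-alcohol.

Step 9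
Reactants: 13 (8R)-allylic alcohol
Product: 14 (2Z,6E,8R,10E)-3,7,11,15-tetramethyl-8-(TIPSO)hexadeca-2,6,10,14-tetraen-1-yl 5-(TBSO)pentanoate
Conditions: TIPSOTf, 2,6-lutidine, CH2Cl2, −78 to 0 °C
Reagents that add atoms: triisopropylsilyl triflate, CC(C)[Si](OS(=O)(=O)C(F)(F)F)(C(C)C)C(C)C
Why: Silylation with a silyl triflate and a hindered base protects the secondary allylic alcohol without ionising it, and the TIPS ether is stable to every later step up to step 20.

Step 10
Reactants: 14 TIPS-protected neryl-type ester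
Product: 16 (2R,3S,6E,8R,10E)-2-[3-(TBSO)propyl]-3-ethenyl-3,7,11,15-tetramethyl-8-(TIPSO)hexadeca-6,10,14-trienoic acid, via boron enolate 15 (not isolated)
Conditions: preformed (4S,5S)-2-bromo-4,5-diphenyl-1,3-bis{[3,5-bis(trifluoromethyl)phenyl]sulfonyl}-1,3,2-diazaborolidine (1.3 equiv), Et3N, toluene/hexane, −78 °C; then −20 to 4 °C; aqueous work-up
Reagents that add atoms: none
Why: Enantioselective Ireland–Claisen rearrangement of a chiral boron ester enolate: the chair transition state with the E(O)-enolate (propyl chain axial) and the (Z)-allyl terminus (methyl equatorial) fixes the C6/C11 relative configuration, and the C2-symmetric bis-sulfonamide on boron selects one of the two enantiomeric chairs.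

Step 11
Reactants: 16 Claisen acid
Product: 17 (2R,3S,6E,8R,10E)-2-[3-(TBSO)propyl]-3-ethenyl-3,7,11,15-tetramethyl-8-(TIPSO)hexadeca-6,10,14-trien-1-ol
Conditions: LiAlH4, Et2O, 0 °C; Fieser work-up
Reagents that add atoms: none
Why: LiAlH4 reduces the acid to the primary alcohol and leaves isolated alkenes and silyl ethers untouched.

Step 12
Reactants: 17 primary alcohol
Product: 18 (2R,3S,6E,8R,10E)-2-[3-(TBSO)propyl]-3-ethenyl-3,7,11,15-tetramethyl-8-(TIPSO)hexadeca-6,10,14-trienal
Conditions: Dess–Martin periodinane, CH2Cl2, 0 °C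
Reagents that add atoms: none
Why: Dess–Martin oxidation gives the α-branched aldehyde under conditions that should not epimerise C6.

Step 13
Reactants: 18 γ,δ-unsaturated aldehyde
Product: 19 (2R,3R,6E,8R,10E)-3-acetyl-2-[3-(TBSO)propyl]-3,7,11,15-tetramethyl-8-(TIPSO)hexadeca-6,10,14-trienal
Conditions: PdCl2 (cat.), CuCl, O2 (1 atm), DMF/H2O 7:1, rt
Reagents that add atoms: water, O
Why: Tsuji–Wacker oxidation (Markovnikov hydroxypalladation) converts the only monosubstituted alkene into the methyl ketone, as known for 4-pentenals from Claisen rearrangements, while the trisubstituted alkenes should not react.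

Step 14
Reactants: 19 1,4-keto aldehyde
Product: 22 (1S,2R,3R,4R)-3-[3-(TBSO)propyl]-1,2-dimethyl-2-(side chain)cyclohexane-1,4-diol, via oxazirconacyclopentane 20 (not isolated), via bicyclic dioxazirconacycle 21 (not isolated)
Conditions: Cp2ZrCl2 (1.2 equiv), EtMgBr (2.4 equiv), THF, −78 °C, 1 h; 19 added at −78 °C (high dilution), then to rt (50 °C if the second insertion is slow); 1 M HCl, 0 °C
Reagents that add atoms: ethylmagnesium bromide, CC[Mg]Br
Why: Proposed new method: Cp2ZrEt2 loses ethane to give the zirconocene–ethylene complex (a zirconacyclopropane, an ethylene 1,2-dianion equivalent), whose two Zr–C bonds insert first the aldehyde and then the tethered methyl ketone, so that one CH2 bonds to the aldehyde carbon (C7–C8) and the other to the ketone carbon (C9–C10); the closest known reactions are the coupling of zirconocene–alkene complexes with one aldehyde or ketone to give oxazirconacyclopentanes, aldehyde insertion into the Zr–C(sp3) bond of zirconacyclopentenes, and the twofold carbonyl insertion into zirconocene–diene complexes that gives 1,6-diols. The cyclohexane closes in the second insertion, a 6-exo-trig addition of the zirconium-bound CH2 to the ketone inside a bicyclic dioxazirconacycle. The C7 carbinol centre is set by Felkin–Anh attack anti to the quaternary C11 (oxygen trans to the silyloxypropyl chain) and is removed in step 15; the C10 centre is set by the O–Zr–O bridge, which forces its oxygen cis to the C7 oxygen, that is trans to the C6 chain and to the C11 methyl. The step needs aldehyde-before-ketone chemoselectivity and no alkene insertion: the aldehyde is the more electrophilic and less hindered carbonyl, the three remaining alkenes are trisubstituted and should not bind zirconocene, and the only terminal alkene was already oxidised in step 13.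

Step 15
Reactants: 22 cis-1,4-diol
Product: 23 (2R,3R,4S)-2-[3-(TBSO)propyl]-4-hydroxy-3,4-dimethyl-3-(side chain)cyclohexan-1-one
Conditions: Dess–Martin periodinane, CH2Cl2, rt
Reagents that add atoms: none
Why: Dess–Martin oxidation converts only the secondary alcohol (the temporary C7 stereocentre) into the ketone, since the tertiary C10 alcohol cannot be oxidised.

Step 16
Reactants: 23 hydroxy ketone
Product: 24 (2Z)-2-{(2S,3R,4S)-2-[3-(TBSO)propyl]-4-hydroxy-3,4-dimethyl-3-(side chain)cyclohexylidene}propanenitrile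
Conditions: diethyl (1-cyanoethyl)phosphonate, KOt-Bu (excess), THF, 0 to 60 °C
Reagents that add atoms: diethyl (1-cyanoethyl)phosphonate, CCOP(=O)(OCC)C(C)C#N
Why: Horner–Wadsworth–Emmons olefination with the small, reactive cyano-phosphonate anion is the precedent for hindered α-branched ring ketones (17-keto steroids), and the linear nitrile rather than the methyl group should end up cis to the more encumbered C6, which is the required geometry.

Step 17
Reactants: 24 unsaturated nitrile
Product: 26 (2Z)-2-{(2S,3R,4S)-2-[3-(TBSO)propyl]-4-hydroxy-3,4-dimethyl-3-(side chain)cyclohexylidene}propanal, via aluminium aldimine 25 (not isolated)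
Conditions: i-Bu2AlH (3 equiv), toluene, −78 °C; aqueous potassium sodium tartrate, rt
Reagents that add atoms: water, O
Why: DIBAL reduction of a nitrile stops at the N-aluminio aldimine at −78 °C, and mild hydrolysis gives the enal with the double-bond geometry unchanged.

Step 18
Reactants: 26 silyl-protected enal
Product: 27 (2Z)-2-{(2S,3R,4S)-4-hydroxy-2-(3-hydroxypropyl)-3,4-dimethyl-3-(side chain)cyclohexylidene}propanal
Conditions: HF·pyridine, pyridine, THF, 0 °C
Reagents that add atoms: none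
Why: Buffered HF·pyridine removes the primary TBS ether much faster than the hindered secondary TIPS ether.

Step 19
Reactants: 27 primary alcohol; 28 myristoyl chloride
Product: 29 3-{(1S,2Z,5S,6R)-5-hydroxy-5,6-dimethyl-2-(1-oxopropan-2-ylidene)-6-(side chain)cyclohexyl}propyl tetradecanoate
Conditions: pyridine, DMAP (cat.), CH2Cl2, 0 °C
Reagents that add atoms: none
Why: Acylation with an acid chloride takes the primary alcohol only, because the tertiary C10 alcohol is unreactive under these conditions.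

Step 20
Reactants: 29 TIPS-protected ester
Product: 30 CNP0171467.2
Conditions: Bu4NF, AcOH (1:1), THF, rt
Reagents that add atoms: none
Why: Acetic acid-buffered fluoride cleaves the secondary silyl ether without ester cleavage or base-mediated isomerisation of the enal.

**Compound list**

1 | 5-[(tert-butyldimethylsilyl)oxy]pentan-1-ol | CC(C)(C)[Si](C)(C)OCCCCCO | starting material
2 | 5-[(tert-butyldimethylsilyl)oxy]pentanoic acid | CC(C)(C)[Si](C)(C)OCCCCC(=O)O | intermediate
3 | nerol, (2Z)-3,7-dimethylocta-2,6-dien-1-ol | CC(C)=CCC/C(C)=C\CO | starting material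
4 | neryl 5-(TBSO)pentanoate | CC(C)=CCC/C(C)=C\COC(=O)CCCCO[Si](C)(C)C(C)(C)C | intermediate
5 | (2Z,6E)-8-hydroxy-3,7-dimethylocta-2,6-dien-1-yl 5-(TBSO)pentanoate | OC/C(C)=C/CC/C(C)=C\COC(=O)CCCCO[Si](C)(C)C(C)(C)C | intermediate
6 | (2Z,6E)-3,7-dimethyl-8-oxoocta-2,6-dien-1-yl 5-(TBSO)pentanoate | O=C/C(C)=C/CC/C(C)=C\COC(=O)CCCCO[Si](C)(C)C(C)(C)C | intermediate
7 | geranyl bromide, (2E)-1-bromo-3,7-dimethylocta-2,6-diene | CC(C)=CCC/C(C)=C/CBr | starting material
8 | geranyl phenyl sulfone | CC(C)=CCC/C(C)=C/CS(=O)(=O)c1ccccc1 | intermediate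
9 | α-lithio geranyl phenyl sulfone | CC(C)=CCC/C(C)=C/C([Li])S(=O)(=O)c1ccccc1 | intermediate
10 | (2Z,6E,10E)-8-hydroxy-3,7,11,15-tetramethyl-9-(phenylsulfonyl)hexadeca-2,6,10,14-tetraen-1-yl 5-(TBSO)pentanoate (C8/C9 diastereomer mixture) | CC(C)=CCC/C(C)=C/C(C(O)/C(C)=C/CC/C(C)=C\COC(=O)CCCCO[Si](C)(C)C(C)(C)C)S(=O)(=O)c1ccccc1 | intermediate
11 | (2Z,6E,10E)-3,7,11,15-tetramethyl-8-oxo-9-(phenylsulfonyl)hexadeca-2,6,10,14-tetraen-1-yl 5-(TBSO)pentanoate (C9 epimer mixture) | CC(C)=CCC/C(C)=C/C(C(=O)/C(C)=C/CC/C(C)=C\COC(=O)CCCCO[Si](C)(C)C(C)(C)C)S(=O)(=O)c1ccccc1 | intermediate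
12 | (2Z,6E,10E)-3,7,11,15-tetramethyl-8-oxohexadeca-2,6,10,14-tetraen-1-yl 5-(TBSO)pentanoate | CC(C)=CCC/C(C)=C/CC(=O)/C(C)=C/CC/C(C)=C\COC(=O)CCCCO[Si](C)(C)C(C)(C)C | intermediate
13 | (2Z,6E,8R,10E)-8-hydroxy-3,7,11,15-tetramethylhexadeca-2,6,10,14-tetraen-1-yl 5-(TBSO)pentanoate | CC(C)=CCC/C(C)=C/C[C@@H](O)/C(C)=C/CC/C(C)=C\COC(=O)CCCCO[Si](C)(C)C(C)(C)C | intermediate
14 | (2Z,6E,8R,10E)-3,7,11,15-tetramethyl-8-(TIPSO)hexadeca-2,6,10,14-tetraen-1-yl 5-(TBSO)pentanoate | CC(C)=CCC/C(C)=C/C[C@@H](O[Si](C(C)C)(C(C)C)C(C)C)/C(C)=C/CC/C(C)=C\COC(=O)CCCCO[Si](C)(C)C(C)(C)C | intermediate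
15 | E(O)-boron enolate of 14 carrying the (4S,5S)-diazaborolidine | CC(C)=CCC/C(C)=C/C[C@@H](O[Si](C(C)C)(C(C)C)C(C)C)/C(C)=C/CC/C(C)=C\CO/C(OB1N(S(=O)(=O)c2cc(cc(c2)C(F)(F)F)C(F)(F)F)[C@@H](c2ccccc2)[C@H](c2ccccc2)N1S(=O)(=O)c1cc(cc(c1)C(F)(F)F)C(F)(F)F)=C\CCCO[Si](C)(C)C(C)(C)C | intermediate
16 | (2R,3S,6E,8R,10E)-2-[3-(TBSO)propyl]-3-ethenyl-3,7,11,15-tetramethyl-8-(TIPSO)hexadeca-6,10,14-trienoic acid | OC(=O)[C@H](CCCO[Si](C)(C)C(C)(C)C)[C@](C)(C=C)CC/C=C(\C)[C@H](O[Si](C(C)C)(C(C)C)C(C)C)C/C=C(\C)CCC=C(C)C | intermediate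
17 | (2R,3S,6E,8R,10E)-2-[3-(TBSO)propyl]-3-ethenyl-3,7,11,15-tetramethyl-8-(TIPSO)hexadeca-6,10,14-trien-1-ol | OC[C@H](CCCO[Si](C)(C)C(C)(C)C)[C@](C)(C=C)CC/C=C(\C)[C@H](O[Si](C(C)C)(C(C)C)C(C)C)C/C=C(\C)CCC=C(C)C | intermediate
18 | (2R,3S,6E,8R,10E)-2-[3-(TBSO)propyl]-3-ethenyl-3,7,11,15-tetramethyl-8-(TIPSO)hexadeca-6,10,14-trienal | O=C[C@H](CCCO[Si](C)(C)C(C)(C)C)[C@](C)(C=C)CC/C=C(\C)[C@H](O[Si](C(C)C)(C(C)C)C(C)C)C/C=C(\C)CCC=C(C)C | intermediate
19 | (2R,3R,6E,8R,10E)-3-acetyl-2-[3-(TBSO)propyl]-3,7,11,15-tetramethyl-8-(TIPSO)hexadeca-6,10,14-trienal | O=C[C@H](CCCO[Si](C)(C)C(C)(C)C)[C@](C)(C(C)=O)CC/C=C(\C)[C@H](O[Si](C(C)C)(C(C)C)C(C)C)C/C=C(\C)CCC=C(C)C | intermediate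
20 | 2,2-bis(η5-cyclopentadienyl)-1-oxa-2-zirconacyclopentane from aldehyde insertion (Cp drawn η1) | C1C[Zr](C2C=CC=C2)(C2C=CC=C2)O[C@H]1[C@H](CCCO[Si](C)(C)C(C)(C)C)[C@](C)(C(C)=O)CC/C=C(\C)[C@H](O[Si](C(C)C)(C(C)C)C(C)C)C/C=C(\C)CCC=C(C)C | intermediate
21 | bicyclic zirconocene 1,4-diolate (dioxazirconacycle bridging C7–O and C10–O; Cp drawn η1) | CC(C)(C)[Si](C)(C)OCCC[C@H]1[C@H]2CC[C@](C)(O[Zr](C3C=CC=C3)(C3C=CC=C3)O2)[C@]1(C)CC/C=C(\C)[C@H](O[Si](C(C)C)(C(C)C)C(C)C)C/C=C(\C)CCC=C(C)C | intermediate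
22 | (1S,2R,3R,4R)-3-[3-(TBSO)propyl]-1,2-dimethyl-2-[(3E,5R,7E)-4,8,12-trimethyl-5-(TIPSO)trideca-3,7,11-trien-1-yl]cyclohexane-1,4-diol | CC(C)(C)[Si](C)(C)OCCC[C@H]1[C@H](O)CC[C@](C)(O)[C@]1(C)CC/C=C(\C)[C@H](O[Si](C(C)C)(C(C)C)C(C)C)C/C=C(\C)CCC=C(C)C | intermediate
23 | (2R,3R,4S)-2-[3-(TBSO)propyl]-4-hydroxy-3,4-dimethyl-3-[(3E,5R,7E)-4,8,12-trimethyl-5-(TIPSO)trideca-3,7,11-trien-1-yl]cyclohexan-1-one | CC(C)(C)[Si](C)(C)OCCC[C@H]1C(=O)CC[C@](C)(O)[C@]1(C)CC/C=C(\C)[C@H](O[Si](C(C)C)(C(C)C)C(C)C)C/C=C(\C)CCC=C(C)C | intermediate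
24 | (2Z)-2-{(2S,3R,4S)-2-[3-(TBSO)propyl]-4-hydroxy-3,4-dimethyl-3-[(3E,5R,7E)-4,8,12-trimethyl-5-(TIPSO)trideca-3,7,11-trien-1-yl]cyclohexylidene}propanenitrile | CC(C)(C)[Si](C)(C)OCCC[C@H]1/C(=C(/C)C#N)CC[C@](C)(O)[C@]1(C)CC/C=C(\C)[C@H](O[Si](C(C)C)(C(C)C)C(C)C)C/C=C(\C)CCC=C(C)C | intermediate
25 | N-(diisobutylaluminio) aldimine of 26 (C10 oxygen as its diisobutylaluminium alkoxide) | CC(C)(C)[Si](C)(C)OCCC[C@H]1/C(=C(/C)C=N[Al](CC(C)C)CC(C)C)CC[C@](C)(O[Al](CC(C)C)CC(C)C)[C@]1(C)CC/C=C(\C)[C@H](O[Si](C(C)C)(C(C)C)C(C)C)C/C=C(\C)CCC=C(C)C | intermediate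
26 | (2Z)-2-{(2S,3R,4S)-2-[3-(TBSO)propyl]-4-hydroxy-3,4-dimethyl-3-[(3E,5R,7E)-4,8,12-trimethyl-5-(TIPSO)trideca-3,7,11-trien-1-yl]cyclohexylidene}propanal | CC(C)(C)[Si](C)(C)OCCC[C@H]1/C(=C(/C)C=O)CC[C@](C)(O)[C@]1(C)CC/C=C(\C)[C@H](O[Si](C(C)C)(C(C)C)C(C)C)C/C=C(\C)CCC=C(C)C | intermediate
27 | (2Z)-2-{(2S,3R,4S)-4-hydroxy-2-(3-hydroxypropyl)-3,4-dimethyl-3-[(3E,5R,7E)-4,8,12-trimethyl-5-(TIPSO)trideca-3,7,11-trien-1-yl]cyclohexylidene}propanal | OCCC[C@H]1/C(=C(/C)C=O)CC[C@](C)(O)[C@]1(C)CC/C=C(\C)[C@H](O[Si](C(C)C)(C(C)C)C(C)C)C/C=C(\C)CCC=C(C)C | intermediate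
28 | myristoyl chloride (tetradecanoyl chloride) | CCCCCCCCCCCCCC(=O)Cl | starting material
29 | 3-{(1S,2Z,5S,6R)-5-hydroxy-5,6-dimethyl-2-(1-oxopropan-2-ylidene)-6-[(3E,5R,7E)-4,8,12-trimethyl-5-(TIPSO)trideca-3,7,11-trien-1-yl]cyclohexyl}propyl tetradecanoate | CCCCCCCCCCCCCC(=O)OCCC[C@H]1/C(=C(/C)C=O)CC[C@](C)(O)[C@]1(C)CC/C=C(\C)[C@H](O[Si](C(C)C)(C(C)C)C(C)C)C/C=C(\C)CCC=C(C)C | intermediate
30 | CNP0171467.2, 3-{(1S,2Z,5S,6R)-5-hydroxy-6-[(3E,5R,7E)-5-hydroxy-4,8,12-trimethyltrideca-3,7,11-trien-1-yl]-5,6-dimethyl-2-(1-oxopropan-2-ylidene)cyclohexyl}propyl tetradecanoate | CCCCCCCCCCCCCC(=O)OCCC[C@H]1/C(=C(/C)C=O)CC[C@](C)(O)[C@]1(C)CC/C=C(\C)[C@H](O)C/C=C(\C)CCC=C(C)C | target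

**Step count and risks**

Total step count: 20. Longest linear sequence: 19 steps (from 1 to 30 through steps 1–3 and 5–20; step 4 is a one-step branch).

Steps most likely to fail:

1. Step 14 (proposed new method). The oxazirconacyclopentane from the first insertion may fail to add to the hindered methyl ketone, in which case protonolysis would simply give the ethyl carbinol; the Felkin/bridge relay may also give poor facial control at C10. The fallback sets out from 19 and comes back at 22, using a cis-vinylene 1,2-dianion equivalent in separate known steps. (Z)-2-(Tributylstannyl)vinyllithium, from (Z)-1,2-bis(tributylstannyl)ethene and n-BuLi, is added to the aldehyde of 19 at −78 °C (Felkin–Anh, aldehyde before ketone) to give the (Z)-stannyl allylic alcohol F1. Iododestannylation with I2 in CH2Cl2 gives the (Z)-vinyl iodide F2. An intramolecular Nozaki–Hiyama–Kishi reaction (CrCl2, cat. NiCl2, DMSO/THF) onto the methyl ketone closes the ring to the cyclohex-2-ene-1,4-diol F3, and any C10 epimer would be separated at this point. Diimide (2-nitrobenzenesulfonyl hydrazide, Et3N) then saturates the cis-disubstituted ring alkene in preference to the trisubstituted ones and gives 22.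

2. Step 10. Control of the enolate geometry or of the enantiotopic chair by the boron controller may be incomplete, and the Lewis-acidic bromoborane may cost a silyl ether. The fallback sets out from 14 and comes back at 17, replacing reagent control by a covalent resolution. A classical Ireland–Claisen rearrangement (LDA, Me3SiCl, THF, −78 °C to rt, E(O)-enolate, then aqueous acid) should give the same relative configuration, as 16 together with its (2S,3R)-diastereomer F4. The mixture is converted (pivaloyl chloride, Et3N; then lithiated (S)-4-benzyl-2-oxazolidinone) into the N-acyl oxazolidinones. The one derived from 16, the imide F5, is separated by chromatography and reduced with LiBH4 to alcohol 17.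

3. Step 16. Addition to the hindered ketone may be slow, so that enolisation (epimerisation at C6) competes, or the wrong alkene isomer may form. The fallback sets out from 23 and comes back at 26, skipping 24. 2-Propenylmagnesium bromide with CeCl3 (THF, −78 °C) adds to the ketone to give the tertiary allylic alcohol F6 (either C7 epimer serves). PCC in CH2Cl2 then effects the Babler–Dauben oxidative 1,3-transposition to the enal 26; the isomer with the formyl group cis to C6 should be favoured because it has the lower allylic strain.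

Further compounds
F1 | step 14 | (Z)-stannyl allylic alcohol: adduct of (Z)-2-(tributylstannyl)vinyllithium and the aldehyde of 19 (Felkin epimer) | CCCC[Sn](CCCC)(CCCC)/C=C\[C@@H](O)[C@H](CCCO[Si](C)(C)C(C)(C)C)[C@](C)(C(C)=O)CC/C=C(\C)[C@H](O[Si](C(C)C)(C(C)C)C(C)C)C/C=C(\C)CCC=C(C)C
F2 | step 14 | (Z)-vinyl iodide corresponding to F1 | I/C=C\[C@@H](O)[C@H](CCCO[Si](C)(C)C(C)(C)C)[C@](C)(C(C)=O)CC/C=C(\C)[C@H](O[Si](C(C)C)(C(C)C)C(C)C)C/C=C(\C)CCC=C(C)C
F3 | step 14 | cyclohex-2-ene-1,4-diol analogue of 22 | CC(C)(C)[Si](C)(C)OCCC[C@H]1[C@H](O)C=C[C@](C)(O)[C@]1(C)CC/C=C(\C)[C@H](O[Si](C(C)C)(C(C)C)C(C)C)C/C=C(\C)CCC=C(C)C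
F4 | step 10 | (2S,3R,6E,8R,10E)-diastereomer of acid 16 | OC(=O)[C@@H](CCCO[Si](C)(C)C(C)(C)C)[C@@](C)(C=C)CC/C=C(\C)[C@H](O[Si](C(C)C)(C(C)C)C(C)C)C/C=C(\C)CCC=C(C)C
F5 | step 10 | N-acyl (S)-4-benzyl-2-oxazolidinone of acid 16 | O=C1OC[C@H](Cc2ccccc2)N1C(=O)[C@H](CCCO[Si](C)(C)C(C)(C)C)[C@](C)(C=C)CC/C=C(\C)[C@H](O[Si](C(C)C)(C(C)C)C(C)C)C/C=C(\C)CCC=C(C)C
F6 | step 16 | tertiary allylic alcohol from addition of 2-propenylmagnesium bromide to the C7 ketone of 23 | CC(C)(C)[Si](C)(C)OCCC[C@H]1C(O)(C(C)=C)CC[C@](C)(O)[C@]1(C)CC/C=C(\C)[C@H](O[Si](C(C)C)(C(C)C)C(C)C)C/C=C(\C)CCC=C(C)C
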